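The route rests on opening the pyrrole ring of the bromine-free indole at two bonds, N1'–C7a' and C3'–C3a'. This works because N1' and C3' hang on the adjacent carbons C7a' and C3a' of an otherwise unsubstituted, symmetrical benzo ring, which can therefore be delivered as benzyne. The precursor is the finished 2-(6-bromoindol-3-yl)imidazole carrying a TsNH–CH2–C(=O)– chain (N1', C2', C3') on imidazole C4, with every other nitrogen sulfonylated. In one operation the sulfonamide nitrogen is arylated, the ortho aryl anion closes onto the ketone, and loss of water leaves the second indole. One basic hydrolysis then removes all three sulfonyl groups.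

Key step: step 8

Remark on the chemistry: the imidazole N–H of the target moves freely between the two ring nitrogens, so the 2,4- and 2,5-disubstituted drawings are one compound. Primed locants refer to the bromine-free indole. Ts = tosyl = 4-methylbenzenesulfonyl.

Choice of spectator groups: the bromoindole nitrogen carries tosyl rather than a carbamate because it must survive a silyl triflate, NBS, fluoride and a hot acid dehydration. The imidazole carries dimethylsulfamoyl because N-arylsulfonylimidazoles hand their sulfonyl group to nucleophiles. All three groups are cleaved by hydroxide.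

Step 1
Reactants: 1 6-bromoindole
Product: 3 6-bromo-1H-indole-3-carbonitrile, via N-chlorosulfonyl carboxamide 2 (not isolated)
Conditions: ClSO2NCO (1.1 equiv), MeCN, 0 °C; then DMF, 0 °C to rt; aqueous work-up
Reagents that add atoms: chlorosulfonyl isocyanate, O=C=NS(=O)(=O)Cl
Why: Electrophilic substitution at the nucleophilic indole C3 by chlorosulfonyl isocyanate, followed by DMF-induced fragmentation of 2 (CSI/DMF cyanation), is a standard entry to 3-cyanoindoles and leaves the C6–Br bond alone.

Step 2
Reactants: 3 6-bromo-1H-indole-3-carbonitrile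
Product: 4 6-bromo-1H-indole-3-carboximidamide hydrochloride
Conditions: AlMe3 (5 equiv), NH4Cl (5 equiv), toluene, 0 °C to rt; add 3, 90 °C; quench on SiO2/CHCl3, elute with MeOH
Reagents that add atoms: ammonium chloride, [NH4+].[Cl-]
Why: Garigipati amidine synthesis, in which MeAl(Cl)NH2 binds the nitrile nitrogen as a Lewis acid and transfers NH2 to carbon, should overcome the low electrophilicity of this vinylogous cyanamide, with the excess reagent covering the indole N–H.

Step 3
Reactants: 5 2,3-butanedione
Product: 6 1-bromobutane-2,3-dione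
Conditions: Br2 (0.95 equiv, dropwise), CHCl3, 50 °C; distillation under reduced pressure
Reagents that add atoms: bromine, BrBr
Why: Acid-autocatalysed enol bromination of a methyl ketone, where a slight deficit of bromine and the distillation keep the 1,4-dibromide out.

Step 4
Reactants: 4 6-bromo-1H-indole-3-carboximidamide hydrochloride; 6 1-bromobutane-2,3-dione
Product: 7 1-[2-(6-bromo-1H-indol-3-yl)-1H-imidazol-4-yl]ethan-1-one
Conditions: KHCO3 (4 equiv), THF/H2O (4:1), reflux; 6 in THF added over 1 h
Reagents that add atoms: none
Why: Amidine–α-haloketone imidazole synthesis, in which one amidine nitrogen displaces bromide, the other condenses with the adjacent carbonyl and loss of water aromatises the ring, so the remote carbonyl remains as the 4-acetyl group and bicarbonate is too weak to touch the indole N–H.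

Step 5
Reactants: 7 1-[2-(6-bromo-1H-indol-3-yl)-1H-imidazol-4-yl]ethan-1-one
Product: 9 4-acetyl-2-(6-bromo-1-tosylindol-3-yl)-N,N-dimethylimidazole-1-sulfonamide, via N1-sulfamoyl imidazole 8 (not isolated)
Conditions: NaH (1.05 equiv), THF/DMF, 0 °C; Me2NSO2Cl (1.05 equiv), 0 °C to rt; then NaH (1.1 equiv), 0 °C; TsCl (1.15 equiv), 0 °C to rt
Reagents that add atoms: dimethylsulfamoyl chloride, CN(C)S(=O)(=O)Cl; 4-methylbenzenesulfonyl chloride, Cc1ccc(cc1)S(=O)(=O)Cl
Why: Sequential N-sulfonylation steered by acidity, since the first equivalent of NaH removes only the much more acidic imidazole N–H (sulfamoylated at the nitrogen remote from the acetyl group) and the second frees the indole nitrogen, which is still more acidic than the methyl ketone, for tosylation.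

Step 6
Reactants: 9 4-acetyl-2-(6-bromo-1-tosylindol-3-yl)-N,N-dimethylimidazole-1-sulfonamide
Product: 11 4-(bromoacetyl)-2-(6-bromo-1-tosylindol-3-yl)-N,N-dimethylimidazole-1-sulfonamide, via trimethylsilyl enol ether 10 (not isolated)
Conditions: TMSOTf (1.3 equiv), Et3N (1.6 equiv), CH2Cl2, 0 °C; cold aq. NaHCO3 wash, solvent change; NBS (1.05 equiv), THF, 0 °C
Reagents that add atoms: N-bromosuccinimide, O=C1CCC(=O)N1Br; trimethylsilyl trifluoromethanesulfonate, C[Si](C)(C)OS(=O)(=O)C(F)(F)F (its silyl group stays only in 10)
Why: Soft enolisation to the silyl enol ether and electrophilic bromination with NBS should stop at the monobromide, because 10 is far more nucleophilic than the N-tosylated, C3-substituted indole and the medium stays non-acidic.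

Step 7
Reactants: 11 4-(bromoacetyl)-2-(6-bromo-1-tosylindol-3-yl)-N,N-dimethylimidazole-1-sulfonamide; 12 p-toluenesulfonamide
Product: 13 N-{2-[2-(6-bromo-1-tosylindol-3-yl)-1-(dimethylsulfamoyl)imidazol-4-yl]-2-oxoethyl}-4-methylbenzenesulfonamide
Conditions: 12 (4 equiv), K2CO3 (2 equiv), acetone, rt; 11 added slowly; aq. NH4Cl work-up
Reagents that add atoms: none
Why: SN2 N-alkylation of the tosylamide anion by a reactive α-bromo ketone is the standard preparation of N-tosyl phenacylamines, and the excess of 12 with slow addition of 11 suppresses double alkylation.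

Step 8
Reactants: 13 N-{2-[2-(6-bromo-1-tosylindol-3-yl)-1-(dimethylsulfamoyl)imidazol-4-yl]-2-oxoethyl}-4-methylbenzenesulfonamide; 14 2-(trimethylsilyl)phenyl trifluoromethanesulfonate
Product: 17 2-(6-bromo-1-tosylindol-3-yl)-1-(dimethylsulfamoyl)-4-(1-tosylindol-3-yl)imidazole, via benzyne 15 (not isolated), via 3-hydroxyindoline 16 (not isolated)
Conditions: 14 (1.5 equiv, added over 2 h), CsF (3.5 equiv), MeCN, rt to 40 °C; filter, evaporate; TsOH·H2O (20 mol %), toluene, 80 °C
Reagents that add atoms: none
Why: Fluoride attacks silicon in 14 and triflate leaves, releasing benzyne 15 slowly, while CsF also deprotonates the only remaining N–H of 13; the sulfonamide anion adds to the strained triple bond (N1'–C7a') and leaves an aryl anion on the neighbouring carbon C3a'. That carbanion attacks the ketone carbon in a 5-exo-trig closure (C3'–C3a') that builds the five-membered ring of 16, and acid then ionises the tertiary benzylic carbinol and removes a C2' proton (E1), so the ring aromatises to the indole of 17. The closest known reaction type is the formal [3+2] aryne annulation of N-sulfonyl and N-aryl α-amino ketones, in which N-arylation is followed by carbonyl capture. The carbinol carbon of 16 forms as a racemate under no control and is planarised on dehydration, so no stereocentre has to be set. Regiochemistry cannot go wrong because unsubstituted benzyne offers two equivalent carbons, and N-selectivity is secured by sulfonylation of both azole nitrogens and by the crowded, electron-poor state of imidazole N3. Capture has to outrun protonation of the aryl anion, which the five-membered transition state, the ketone activated by the electron-poor imidazole and the low stationary concentration of 15 all favour; the C6–Br bond is safe because no metal or organolithium reagent is present.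

Step 9
Reactants: 17 2-(6-bromo-1-tosylindol-3-yl)-1-(dimethylsulfamoyl)-4-(1-tosylindol-3-yl)imidazole
Product: 18 nortopsentin B
Conditions: KOH (12 equiv), 1,4-dioxane/H2O (3:1), reflux, N2; aq. HCl to pH 8
Reagents that add atoms: none
Why: Nucleophilic desulfonylation, in which hydroxide attacks sulfur and expels the stabilised indolide or imidazolide, is known for N-tosylindoles and for 1-(dimethylsulfamoyl)imidazoles alike, while the alcohol-free medium excludes alkyl tosylates that could alkylate the product and the aryl bromide is inert.

Compound list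
1 | 6-bromoindole | Brc1ccc2cc[nH]c2c1 | starting material
2 | 6-bromo-N-(chlorosulfonyl)-1H-indole-3-carboxamide | O=C(NS(=O)(=O)Cl)c1c[nH]c2cc(Br)ccc12 | intermediate
3 | 6-bromo-1H-indole-3-carbonitrile | N#Cc1c[nH]c2cc(Br)ccc12 | intermediate
4 | 6-bromo-1H-indole-3-carboximidamide hydrochloride | [Cl-].NC(=[NH2+])c1c[nH]c2cc(Br)ccc12 | intermediate
5 | 2,3-butanedione | CC(=O)C(C)=O | starting material
6 | 1-bromobutane-2,3-dione | CC(=O)C(=O)CBr | intermediate
7 | 1-[2-(6-bromo-1H-indol-3-yl)-1H-imidazol-4-yl]ethan-1-one | CC(=O)c1c[nH]c(n1)-c1c[nH]c2cc(Br)ccc12 | intermediate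
8 | 4-acetyl-2-(6-bromo-1H-indol-3-yl)-N,N-dimethylimidazole-1-sulfonamide | CC(=O)c1cn(S(=O)(=O)N(C)C)c(n1)-c1c[nH]c2cc(Br)ccc12 | intermediate
9 | 4-acetyl-2-[6-bromo-1-(4-methylbenzenesulfonyl)indol-3-yl]-N,N-dimethylimidazole-1-sulfonamide | CC(=O)c1cn(S(=O)(=O)N(C)C)c(n1)-c1cn(S(=O)(=O)c2ccc(C)cc2)c2cc(Br)ccc12 | intermediate
10 | 2-(6-bromo-1-tosylindol-3-yl)-N,N-dimethyl-4-[1-(trimethylsilyloxy)ethenyl]imidazole-1-sulfonamide | C=C(O[Si](C)(C)C)c1cn(S(=O)(=O)N(C)C)c(n1)-c1cn(S(=O)(=O)c2ccc(C)cc2)c2cc(Br)ccc12 | intermediate
11 | 4-(bromoacetyl)-2-(6-bromo-1-tosylindol-3-yl)-N,N-dimethylimidazole-1-sulfonamide | BrCC(=O)c1cn(S(=O)(=O)N(C)C)c(n1)-c1cn(S(=O)(=O)c2ccc(C)cc2)c2cc(Br)ccc12 | intermediate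
12 | p-toluenesulfonamide | Cc1ccc(cc1)S(N)(=O)=O | starting material
13 | N-{2-[2-(6-bromo-1-tosylindol-3-yl)-1-(dimethylsulfamoyl)imidazol-4-yl]-2-oxoethyl}-4-methylbenzenesulfonamide | Cc1ccc(cc1)S(=O)(=O)NCC(=O)c1cn(S(=O)(=O)N(C)C)c(n1)-c1cn(S(=O)(=O)c2ccc(C)cc2)c2cc(Br)ccc12 | intermediate
14 | 2-(trimethylsilyl)phenyl trifluoromethanesulfonate | C[Si](C)(C)c1ccccc1OS(=O)(=O)C(F)(F)F | starting material
15 | benzyne (1,2-didehydrobenzene) | C1#CC=CC=C1 | intermediate
16 | racemic 2-(6-bromo-1-tosylindol-3-yl)-4-(3-hydroxy-1-tosyl-2,3-dihydroindol-3-yl)-N,N-dimethylimidazole-1-sulfonamide | Cc1ccc(cc1)S(=O)(=O)N1CC(O)(c2cn(S(=O)(=O)N(C)C)c(n2)-c2cn(S(=O)(=O)c3ccc(C)cc3)c3cc(Br)ccc23)c2ccccc12 | intermediate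
17 | 2-(6-bromo-1-tosylindol-3-yl)-1-(dimethylsulfamoyl)-4-(1-tosylindol-3-yl)imidazole | Cc1ccc(cc1)S(=O)(=O)n1cc(-c2cn(S(=O)(=O)N(C)C)c(n2)-c2cn(S(=O)(=O)c3ccc(C)cc3)c3cc(Br)ccc23)c2ccccc12 | intermediate
18 | nortopsentin B, 6-bromo-3-[4-(1H-indol-3-yl)-1H-imidazol-2-yl]-1H-indole | Brc1ccc2c(-c3nc(-c4c[nH]c5ccccc45)c[nH]3)c[nH]c2c1 | target

Total step count: 9. Longest linear sequence: 8 (steps 1, 2, 4, 5, 6, 7, 8, 9). Step 3 is a one-step side branch.

Steps most likely to fail

Step 8. The aryl anion may be protonated before it reaches the carbonyl, whether by solvent, by unreacted sulfonamide or by internal proton transfer from the α-methylene. The reaction would then stop at plain N-phenylation. Fluoride-induced loss of a sulfonyl group followed by arylation of the freed azole nitrogen is a second drain. The fallback makes the same two bonds one after the other by polar chemistry and sets out from 11. Commercial N-(2-iodophenyl)-4-methylbenzenesulfonamide is alkylated with 11 (K2CO3, DMF, rt) to give the N-(2-iodophenyl)-N-tosyl amino ketone F1. Iodine–magnesium exchange with iPrMgCl·LiCl in THF at −78 to −40 °C is far faster at C–I than at C–Br. It is followed by Parham-type closure of the arylmagnesium onto the neighbouring ketone. After the quench this comes back to the route at 16, which the acid treatment of step 8 converts to 17.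

Step 4. The bromodiketone may self-condense or hydrate under base, or both amidine nitrogens may add across the vicinal dicarbonyl, diverting material from the alkylation–cyclisation path. The fallback sets out from 4 and changes the carbon synthon so that no 1,2-dione is present. Commercial 4,4-dimethoxybutan-2-one is chlorinated with SO2Cl2 to 3-chloro-4,4-dimethoxybutan-2-one F2. This is heated with 4 and NaOAc in dioxane. The masked aldehyde carbon becomes imidazole C5 and the chlorinated carbon becomes C4, as in the known haloalkoxyenone–amidine route to 4-acylimidazoles. The sequence comes back at 7.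

Step 2. Addition to the electron-rich nitrile may be sluggish once the indole nitrogen is metalated, and the polar amidine may be hard to free from the aluminium residues. The fallback sets out from 3 and replaces the amide transfer by addition of an α-effect nucleophile and N–O cleavage. NH2OH·HCl and Na2CO3 in refluxing EtOH/H2O give the amidoxime F3. Zn dust in AcOH reduces it to the amidine without touching the aryl bromide. Treatment with HCl in MeOH comes back at 4.

Further compounds
F1 | step 8 | N-{2-[2-(6-bromo-1-tosylindol-3-yl)-1-(dimethylsulfamoyl)imidazol-4-yl]-2-oxoethyl}-N-(2-iodophenyl)-4-methylbenzenesulfonamide | Cc1ccc(cc1)S(=O)(=O)N(CC(=O)c1cn(S(=O)(=O)N(C)C)c(n1)-c1cn(S(=O)(=O)c2ccc(C)cc2)c2cc(Br)ccc12)c1ccccc1I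
F2 | step 4 | racemic 3-chloro-4,4-dimethoxybutan-2-one | CC(=O)C(Cl)C(OC)OC
F3 | step 2 | (Z)-6-bromo-N'-hydroxy-1H-indole-3-carboximidamide | N/C(=N\O)c1c[nH]c2cc(Br)ccc12
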